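Late in both earlier runs the target stands nearly still while dissolved starting material remains: it reads 57.6% at dusk and 52.6% at noon, at one catalyst loading. A catalyst dying after a fixed count of turnovers, each of them giving target, leaves the same percentage at each charge at one loading, but dusk reads 5 percentage points higher than noon, against a scatter of 1 point per reading. This reckoning therefore takes the partner as the limiting reagent, shared with the second substrate, which was never read.

the same everywhere: catalyst 8.6 mol%
- dusk: solid substrate 10 mM; partner 2 equiv; second substrate 2 equiv (in portions, 4); run made earlier; portions every 1.0 min
- noon: solid substrate 15 mM; partner 2 equiv; second substrate 2 equiv (in portions, 4); run made earlier; portions every 1.0 min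
- flask: solid substrate 20 mM; partner 2.00 equiv; second substrate 2.00 equiv (in portions, 4); the portions of second substrate follow each other after 1.0 min, the first at the start; time 2.0 h

- dusk (time / min: target / %, starting material / %): 25.0: 45.8, 55.0; 50.0: 53.9, 46.9; 80.0: 55.4, 44.7; 90.0: 57.1, 43.1; 120: 57.6, 42.6
- noon (time / min: target / %, starting material / %): 10.0: 33.8, 66.4; 20.0: 46.3, 51.9; 30.0: 50.0, 51.4; 60.0: 52.3, 47.1; 120: 52.6, 47.2

(readings scatter by 1 percentage point)

- which holds at 2.0 h: what has brought the reaction to rest, or that it has not come to rest (for what has run out or reacted, a solid counts together with what of it has only dissolved) (it is still moving / all of the solid substrate has reacted / no working catalyst is left / the partner has run out first)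
- the target standing at 2.0 h, as a percentage of the solid substrate charged
- the starting material standing at 2.0 h, as a percentage of the solid substrate charged

- given per volume of solution although it is solid: solid substrate
- at the start none of the solid substrate is in solution
- what has only dissolved of solid substrate counts as not reacted
- the reaction counts as stopped when no species that holds the solid substrate changes by six tenths of a point or more over the second half of the time
- starting material means what is dissolved; the solid is not counted in it

Read from the last target readings, with their scatter, dusk gives 3.47 and noon 3.80 for the partner cost r, the equivalents of partner charged per equivalent of target at rest. Carried along a straight line to the new flask, r becomes 4.13. The ledger per equivalent of solid substrate then reads: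

partner charged: 2.00 equiv

to target, charge divided by r: 48.4%

to second substrate: 1.52 equiv, out of 2.00 equiv

Going round once more, the second substrate can absorb that entry, so the first answer stands and the books close with 51.6% starting material.

The forecast gives 48.5% (45% to 52%) and 51% (44% to 55%), close to this ledger, but its end differs: no working catalyst is left. “The stall therefore points to catalyst death”

The flask gives 43.8% target and 56.2% starting material, with 0% of the partner and 22% of the second substrate left and 100% of the catalyst live: the partner has run out first.

    solid substrate ⇌ starting material, rate k1*(cs1 - [starting material]) while solid is left; crystals form when [starting material] > cs1 (solubility = 20.0 mM, k = 0.130 min⁻¹)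
    starting material + partner + catalyst → catalyst + target (k = 4000 M⁻² min⁻¹)
    second substrate + partner + catalyst → catalyst + second product (k = 5600 M⁻² min⁻¹)

Removing the loss of second substrate to second product lifts conversion of the solid substrate from 43.8% to >99.9%. The flask's partner cost is 4.56, higher than the projected 4.13, so its target falls below the ledger's.

For a neighbouring flask at 8.0 mM of solid substrate, with the same equivalents and loading, the same line gives r = 3.34 and so 59.9% target; that neighbour, computed, gives 57.2%, with 1.4% of its partner left.

The earlier runs and the new flask stem from a simulated flask with constants of no real substance, and the scatter is random.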